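# Proposed total synthesis of CNP0175424.2 (compound 29) by cycloreversion of a cyclobutene–cyclohexenone photoadduct

## Analysis of the target

Target 29 is a germacranolide: a ten-membered carbocycle (C1–C10) fused across C6–C7 to a butenolide (O–C6, C7=C11, C12 lactone carbonyl) whose C11 carries the C13 acetoxymethyl group. Around the ring sit a C1 ketone, a C10 tertiary acetate with the C14 methyl, a 4,5-epoxide with the C15 methyl on C4, the lactone CH–O at C6 and an angelate at C8. There are five stereocenters: 4R, 5R, 6S, 8S and 10R. C4, C5 and C6 are contiguous, whereas C8 and C10 are each insulated from their neighbours by one carbon (C7 trigonal, C9 methylene). The epoxide is trans, with C3 and C6 on opposite sides, so it derives from an E-C4=C5 alkene; in a flat drawing the oxygens at C6, C8 and C10 lie on one face. The sensitive groups are the angelate (isomerizes to the tiglate with nucleophiles or radicals), the 13-acetoxy butenolide (an allylic acetate on an acceptor alkene), the tertiary α-acetoxy ketone (cannot be epimerized, prone to ketol shift) and the trisubstituted epoxide (acid). The difficulty is a medium ring with no rigid scaffold, remote stereochemical relationships, and labile groups that dictate the order of events. The strategy rests on a masked 1,5-diene: C4=C5 is hidden in the epoxide and C1=C10 in the ketol, which is an oxidized enol ether. Because C1/C4 and C5/C10 face each other across the ring, joining them gives a bicyclo[2.2.0]hexane that carries ring C5–C10 as a cyclohexanone; this is tricyclic ketone 14.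

## Retrosynthetic reasoning

**Epoxide (29 ⇒ 28).** The C4–O and C5–O bonds are cut last, back to E-alkene 28. At that stage C4=C5 is the only electron-rich alkene, and an epoxide made in the final step never meets fluoride, heat or acylation conditions. The forward reaction has to deliver oxygen to the alkene face that carries the C6 lactone oxygen.

**Esters (28 ⇒ 27 ⇒ 24 + 25).** The two acyl C–O bonds are cut next. Diol 24 has a secondary C8 hydroxyl and a tertiary C10 hydroxyl, so angelic acid 25 can be placed on C8 by reactivity alone and the acetate then goes onto the only hydroxyl left. No protecting group has to distinguish the two oxygens.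

**C10–O bond (24 ⇒ 22).** The ketol is traced to the C1=C10 silyl enol ether of 22. The enol ether fixes the regiochemistry (oxygen at C10, carbonyl at C1), and its oxidation by a peracid is selective because it is the most electron-rich alkene of 22.

**Butenolide (22 ⇒ 20 ⇒ 18 ⇒ 15 + 17; 17 ⇒ 16).** The lactone C–O bond, the C6–H bond, the C7=C11 double bond and the C7–C11 bond are cut in that order. This leads to dienone 15 and acetoxypyruvate 17, which brings C11, C12 and C13 at the right oxidation levels and is made from bromopyruvate 16. The annulation is placed before the C1 ketone is unmasked. In 15 the C6 ketone has only one enolizable α-carbon (C7); once C1 is a ketone, C2 would compete for the base. The forward sequence therefore needs an aldol at C7, loss of water through the C6 enolate, a face-selective 1,2-reduction at C6 and ring closure onto the ester.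

**Ten-membered ring (15 ⇒ 14).** The C4=C5 and C1=C10 double bonds of 15 are exchanged for the σ-bonds C1–C4 and C5–C10 of tricycle 14. This is the central disconnection. It replaces a medium-ring closure by the opening of three small rings and gives the enone and the enol ether in one step, at the positions and oxidation levels the later steps use. The forward reaction must place the trans geometry at C4=C5. That outcome depends on the relative configuration of C8 and the ring fusion in 14: the silyloxy group has to be cis to the cyclobutane. The diastereomer with the silyloxy group trans to the cyclobutane would open through the other chair and give the Z-enone.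

**Tricycle (14 ⇒ 13 ⇒ 12 ⇒ 11 ⇒ 8 + 9).** The C1–C10 and C4–C5 bonds of the central cyclobutane are cut in the sense of an enone–alkene photocycloaddition, giving a 3-methylcyclohexenone and a 2-methylcyclobutanone enol ether. An intermolecular addition would not control the face of the enone. The C8 oxygen of 8 and the enol oxygen of 9 are therefore joined through one silicon atom in 11. The three-atom O–Si–O link can only deliver the alkene to the face that carries O8 and can only join C1 to C10. The bridge of 12 has to be taken out again (13) before heating, because it would hold C1 and O8 syn-diaxial and lock the wrong chair.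

**Enone (8 ⇒ 7 ⇒ 6 ⇒ 5 ⇒ 3 ⇒ 2 ⇒ 1).** The methyl group and the enone are traced by an oxidative 1,3-transposition to silyloxy enone 5. Enone 5 comes from meso diol 2 by enzymatic desymmetrization (3), oxidation and loss of the acetate. Diol 2 comes from the symmetrical triol 1. One enzymatic step sets the only stereocenter the route carries forward (C8); every other center is derived from it or from a reagent.

## Alternatives that were turned down

**Alternative 1:** The C5–C6 bond and the lactone C–O bond are cut. This leaves an open chain with an E-alkenyl iodide at C5 and an aldehyde at C6 that sits cis to a methyl ester on the C7=C11 alkene. In the forward step, divalent chromium (regenerated at a cathode) with a nickel co-catalyst turns the iodide into an alkenylchromium species. This adds to the aldehyde, and the alkoxide closes the butenolide to give A1.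
- For it: the C4=C5 geometry is fixed in the acyclic iodide, C10 and C8 are set before the ring exists, the ester is cis to C6 by construction, and the route is convergent. On alkene geometry and on the C10 configuration it is stronger than the chosen route.
- Against it: a ten-membered ring is closed by C–C bond formation at a trisubstituted alkenyl carbon, which needs dilution. C6 is created in that step under macrocyclic control that cannot be predicted. The linear precursor, with three stereocenters and a formyl alkylidene ester that isomerizes and cyclizes easily, is long to make. C1 arrives as a protected alcohol that still has to be oxidized.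
- Comparison: the chosen strategy gives up the built-in alkene geometry. In exchange it has no macrocyclization, a short approach to the ring from two small cyclic partners, and C6 set afterwards by a chiral reagent.

**Alternative 2:** The ring is traced back to a 1-alkenyl-2-isopropenylcyclohexanol from the menthane chiral pool. In the forward step the potassium alkoxide undergoes an anionic oxy-Cope shift that forms C8–C9 and opens the six-membered ring to the ten-membered C6 enolate, giving A2 with an E-C1=C10 alkene.
- For it: this ring expansion is among the most reliable entries to germacranes, the starting material is cheap and enantiopure, the new alkene geometry is secure, and the C6 enolate could be used directly at C7. On the reliability of the ring-forming step it is stronger than the chosen route.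
- Against it: it gives C1=C10 but no C4=C5; C4 arrives as a saturated methyl-bearing stereocenter that is later destroyed. The E-enone needed for the trans-epoxide would have to be made by dehydrogenation of a medium-ring ketone, with a free choice between C5 and C7 and no control of geometry. The benzyl ether at C8 would have to be removed in the presence of alkenes, an epoxide and the angelate.
- Comparison: the chosen strategy delivers both alkenes of the masked 1,5-diene at once, in the right places and oxidation states.

**Alternative 3:** The C2–C3 bond is cut. In the forward step a zerovalent palladium phosphine catalyst ionizes an allylic carbonate at C3, and the carbanion of a C2 β-keto ester attacks the π-allyl terminus to give A3.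
- For it: the oxygens at C6, C8 and C10 and the butenolide carbons are in place before ring closure, the conditions are neutral, and the nucleophile is soft. On functional-group completeness at the ring-closing stage it is stronger than the chosen route.
- Against it: attack at the other allyl terminus (C5) would give an eight-membered ring, and syn–anti interconversion of the π-allyl can erode the E geometry. The activating ester must then be removed next to a tertiary α-acetoxy ketone. The open-chain precursor needs five different protecting groups and a long linear sequence.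
- Comparison: the chosen strategy needs two silyl groups and far fewer steps to the ring, and pays with a conformational, not a constitutional, control of alkene geometry.

Key step: step 10

Assumption: the lipase in step 2 is taken to acetylate the R-configured carbinol of 2, the sense predicted by the empirical size rule for lipase acylation of secondary alcohols; the fallback for step 2 covers the opposite sense.

Remark on numbering: from compound 11 on, ring positions are given in germacrane numbering. The enone carbonyl carbon is C6, its α-carbon C5, its β-carbon C10 and the carbinol carbon C8; the cyclobutene carbons are C1 (oxygen-bearing), C2, C3 and C4 (methyl-bearing).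

## Route

Step 1
Reactants: 1 cis,cis-cyclohexane-1,3,5-triol
Product: 2 all-cis-5-[(tert-butyldimethylsilyl)oxy]cyclohexane-1,3-diol (meso)
Conditions: TBSCl (0.9 equiv), imidazole, DMF, 0 °C to rt
Reagents that add atoms: tert-butyldimethylsilyl chloride, CC(C)(C)[Si](C)(C)Cl
Why: Silylation of one of three equivalent secondary hydroxyl groups; a deficit of silyl chloride should keep bis-silylation low and unreacted triol stays in the aqueous phase. The product keeps a mirror plane, as the next step requires.

Step 2
Reactants: 2 all-cis-5-[(tert-butyldimethylsilyl)oxy]cyclohexane-1,3-diol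
Product: 3 (1R,3S,5S)-3-[(tert-butyldimethylsilyl)oxy]-5-hydroxycyclohexyl acetate
Conditions: vinyl acetate, lipase from Burkholderia cepacia (Amano PS), t-BuOMe, 30 °C
Reagents that add atoms: vinyl acetate, CC(=O)OC=C
Why: Enzymatic desymmetrization of a meso 1,3-diol by irreversible transesterification; the enzyme distinguishes the two enantiotopic carbinols and is taken to acylate the R-configured one. This turns the silyloxy-bearing carbon (later C8) into a stereocenter of defined configuration.

Step 3
Reactants: 3 (1R,3S,5S)-3-[(tert-butyldimethylsilyl)oxy]-5-hydroxycyclohexyl acetate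
Product: 5 (R)-5-[(tert-butyldimethylsilyl)oxy]cyclohex-2-en-1-one, via keto acetate 4 (not isolated)
Conditions: 1,1,1-triacetoxy-1,1-dihydro-1,2-benziodoxol-3(1H)-one, CH2Cl2, 0 °C to rt; then DBU, 0 °C
Reagents that add atoms: none
Why: Periodinane oxidation of the free carbinol followed by E1cB loss of acetic acid from the β-acetoxy ketone. Acetate is a far better leaving group than the silyloxide on the other β-carbon, so the silyl ether and its stereocenter are kept.

Step 4
Reactants: 5 (R)-5-[(tert-butyldimethylsilyl)oxy]cyclohex-2-en-1-one
Product: 6 (5R)-5-[(tert-butyldimethylsilyl)oxy]-1-methylcyclohex-2-en-1-ol (both C1 epimers)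
Conditions: MeLi, CeCl3, THF, −78 °C; H2O
Reagents that add atoms: methyllithium, [Li]C
Why: 1,2-Addition of the weakly basic organocerium reagent to the enone carbonyl, which avoids α'-deprotonation and β-elimination of the silyloxy group. The new carbinol center is lost in the next step, so its configuration does not matter.

Step 5
Reactants: 6 (5R)-5-[(tert-butyldimethylsilyl)oxy]-1-methylcyclohex-2-en-1-ol
Product: 7 (S)-5-[(tert-butyldimethylsilyl)oxy]-3-methylcyclohex-2-en-1-one
Conditions: pyridinium chlorochromate [C5H5NH][CrO3Cl], 4 Å molecular sieves, CH2Cl2, rt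
Reagents that add atoms: pyridinium chlorochromate, [O-][Cr](=O)(=O)Cl.c1cc[nH+]cc1
Why: Babler–Dauben oxidative transposition of a tertiary allylic alcohol: chromate ester, [3,3] shift, then oxidation, which puts the carbonyl on the former alkene terminus and the methyl on the enone β-carbon. The stereocenter is untouched; its descriptor changes from R to S only because the carbonyl has moved to the other flank.

Step 6
Reactants: 7 (S)-5-[(tert-butyldimethylsilyl)oxy]-3-methylcyclohex-2-en-1-one
Product: 8 (S)-5-hydroxy-3-methylcyclohex-2-en-1-one
Conditions: HF·pyridine, pyridine, THF, 0 °C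
Reagents that add atoms: none
Why: Buffered fluoride desilylation; basic fluoride sources are avoided because the β-hydroxy enone can lose water and aromatize.

Step 7
Reactants: 9 2-methylcyclobutanone; 8 (S)-5-hydroxy-3-methylcyclohex-2-en-1-one
Product: 11 (S)-3-methyl-5-({[(2-methylcyclobut-1-en-1-yl)oxy]di(propan-2-yl)silyl}oxy)cyclohex-2-en-1-one, via enol silyl triflate 10 (not isolated)
Conditions: 9, iPr2Si(OTf)2 (1.05 equiv), Et3N, CH2Cl2, −78 to 0 °C; then 8, Et3N, 0 °C
Reagents that add atoms: diisopropylsilyl bis(trifluoromethanesulfonate), CC(C)[Si](OS(=O)(=O)C(F)(F)F)(OS(=O)(=O)C(F)(F)F)C(C)C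
Why: Soft enolization and O-silylation of the ketone with a silyl triflate and amine should give mainly the more substituted (tetrasubstituted) enol ether, and the remaining Si–OTf bond is then displaced by the secondary alcohol. This is the sequential formation of an unsymmetrical silyl bis-ether (temporary silicon connection).

Step 8
Reactants: 11 (S)-3-methyl-5-({[(2-methylcyclobut-1-en-1-yl)oxy]di(propan-2-yl)silyl}oxy)cyclohex-2-en-1-one
Product: 13 cis-anti-cis 2,9-dihydroxy-1,5-dimethyltricyclo[4.4.0.0(2,5)]decan-7-one (C8 hydroxyl cis to the cyclobutane), via silylene-bridged photoadduct 12 (not isolated)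
Conditions: hν (350 nm, Pyrex), degassed toluene (0.005 M), 0 °C; then HF·pyridine, pyridine, THF, 0 °C
Reagents that add atoms: none
Why: Intramolecular enone–alkene [2+2] photocycloaddition through the enone triplet. The three-atom O–Si–O link lets C1 reach only C10 and only on the face that carries O8, so it fixes the head-to-tail regiochemistry (C1–C10, C4–C5), the cis-anti-cis fusion (O1 turned toward the six-membered ring) and the cis relation of cyclobutane and O8. The four new stereocenters (C1, C4, C5, C10) are thus all controlled by C8, and fluoride then removes the bridge.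

Step 9
Reactants: 13 cis-anti-cis 2,9-dihydroxy-1,5-dimethyltricyclo[4.4.0.0(2,5)]decan-7-one
Product: 14 cis-anti-cis 1,5-dimethyl-2,9-bis(triethylsilyloxy)tricyclo[4.4.0.0(2,5)]decan-7-one (germacrane numbering: C6 ketone, C8 and C1 silyloxy groups, C8 silyloxy cis to the cyclobutane and trans to the C10 methyl)
Conditions: TESOTf (2.5 equiv), 2,6-lutidine, CH2Cl2, −78 to 0 °C
Reagents that add atoms: triethylsilyl trifluoromethanesulfonate, CC[Si](CC)(CC)OS(=O)(=O)C(F)(F)F
Why: A silyl triflate with a hindered pyridine base silylates both the secondary and the tertiary (cyclobutanol) hydroxyl. The β-hydroxy ketone never meets a strong base, and lutidine does not enolize the ketone at this temperature.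

Step 10
Reactants: 14 cis-anti-cis 1,5-dimethyl-2,9-bis(triethylsilyloxy)tricyclo[4.4.0.0(2,5)]decan-7-one
Product: 15 (4E,8S)-4,10-dimethyl-1,8-bis(triethylsilyloxy)cyclodeca-1(10),4-dien-6-one (C2 and C9 cis on C1=C10)
Conditions: toluene (0.01 M), Et3N (1 vol %), base-washed sealed tube, 160–170 °C
Reagents that add atoms: none
Why: Heat breaks the central C1–C4 bond of the bicyclo[2.2.0]hexane first, because it is the most strained bond and gives a 1,4-diyl ending in a silyloxy-substituted and a tertiary radical; the diyl then cleaves the C5–C10 bond, the more substituted of its two β-bonds, which leads to a conjugated enone and a tetrasubstituted enol ether instead of two vinyl groups. The closest known reaction type is the thermal cycloreversion of cyclobutene–cyclohexenone photoadducts to cis,trans-cyclodeca-1,5-dienes. The ten-membered ring is not closed by bond formation: it is set free as the periphery of the tricycle when the two shared bonds break, so no cyclization entropy or dilution is involved. No stereocenter is made; C1, C4, C5 and C10 become trigonal and C8 is untouched. The step needs E geometry at C4=C5, and this is decided by which chair the diyl ring (C1–C2–C3–C4–C5–C10) adopts together with the cis-fused cyclohexanone: with the C8 silyloxy group cis to C1, the cyclohexanone chair that keeps this group and the C10–C1 bond equatorial carries the C10 methyl axial, which is the equatorial position on the diyl chair, so that C6 is equatorial and C9 axial there. Scission of C5–C10 from this chair leaves C6 anti to C3 (E-C4=C5) and C9 syn to C2 (ring-cis C1=C10); the other chair would hold the silyloxy group and C1 in a syn-diaxial clash and would have to place the trans geometry at the tetrasubstituted C1=C10 bond. The second requirement is that the 1,5-diene does not go on to the divinylcyclohexanone by Cope rearrangement: conjugation of C4=C5 with the ketone and the high substitution of both alkenes lower the driving force, and the temperature is kept at the lowest value that opens the tricycle. A trace of amine and base-washed glass protect the silyl enol ether.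

Step 11
Reactants: 16 ethyl bromopyruvate
Product: 17 ethyl 3-acetoxy-2-oxopropanoate
Conditions: KOAc, 18-crown-6 (cat.), MeCN, 0 °C to rt
Reagents that add atoms: potassium acetate, CC(=O)[O-].[K+]
Why: SN2 displacement of the activated primary bromide of an α-halo ketone by acetate.

Step 12
Reactants: 15 (4E,8S)-4,10-dimethyl-1,8-bis(triethylsilyloxy)cyclodeca-1(10),4-dien-6-one; 17 ethyl 3-acetoxy-2-oxopropanoate
Product: 18 ethyl 3-acetoxy-2-hydroxy-2-[(8S)-4,10-dimethyl-6-oxo-1,8-bis(triethylsilyloxy)cyclodeca-1(10),4-dien-7-yl]propanoate (mixture at C7 and C11)
Conditions: LiN(iPr)2, THF, −78 °C; then 17, −78 °C; AcOH, −78 °C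
Reagents that add atoms: none
Why: Kinetic deprotonation of the enone on its saturated side gives the cross-conjugated C7 enolate; C1 is still masked as the silyl enol ether, so no second ketone competes. Aldol addition to the very electrophilic keto carbonyl of 17 forms C7–C11, and the cold acidic quench guards against retro-aldol, acetyl migration and β-elimination of the C8 silyloxy group. C7 and C11 both become trigonal later, so their configuration is irrelevant.

Step 13
Reactants: 18 ethyl 3-acetoxy-2-hydroxy-2-[(8S)-4,10-dimethyl-6-oxo-1,8-bis(triethylsilyloxy)cyclodeca-1(10),4-dien-7-yl]propanoate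
Product: 20 ethyl 3-acetoxy-2-[(8S)-4,10-dimethyl-6-oxo-1,8-bis(triethylsilyloxy)cyclodeca-1(10),4-dien-7-ylidene]propanoate (both C7=C11 isomers), via tertiary mesylate 19 (not isolated)
Conditions: MsCl, Et3N, CH2Cl2, −20 to 0 °C
Reagents that add atoms: none
Why: Sulfonylation of the tertiary aldol hydroxyl and E1cB elimination through the C6 enolate; C7–H is the only acidic hydrogen next to the leaving group. The geometry of the new tetrasubstituted alkene is not controlled and is not needed, because the next step converges.

Step 14
Reactants: 20 ethyl 3-acetoxy-2-[(8S)-4,10-dimethyl-6-oxo-1,8-bis(triethylsilyloxy)cyclodeca-1(10),4-dien-7-ylidene]propanoate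
Product: 22 (4E,6R,8S)-13-acetoxy-1,8-bis(triethylsilyloxy)germacra-1(10),4,7(11)-trien-12,6-olide, via hydroxy ester 21 (not isolated)
Conditions: (S)-1-methyl-3,3-diphenyltetrahydro-1H,3H-pyrrolo[1,2-c][1,3,2]oxazaborole (0.5 equiv), catecholborane, toluene, −78 °C; aqueous work-up; then hν (254 nm, quartz), Et3N (cat.), MeCN, 0 °C
Reagents that add atoms: none
Why: Corey–Bakshi–Shibata reduction: the oxazaborolidine binds the ketone on the side of its smaller flank (C5–H) and delivers hydride so that the fully substituted C7 takes the role of the large group, which should give 6R (6S in the target once C5 is oxygenated); the aprotic borane leaves the silyl enol ether and the esters alone. The isomer with the ester cis to O6 lactonizes spontaneously; the other is isomerized by direct excitation of the enoate (the isolated alkene and the enol ether do not absorb at 254 nm) and is drained by lactonization.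

Step 15
Reactants: 22 (4E,6R,8S)-13-acetoxy-1,8-bis(triethylsilyloxy)germacra-1(10),4,7(11)-trien-12,6-olide
Product: 24 (4E,6R,8S,10R)-13-acetoxy-8,10-dihydroxy-1-oxogermacra-4,7(11)-dien-12,6-olide, via silyloxy epoxide 23 (not isolated)
Conditions: mCPBA (1.05 equiv), NaHCO3, CH2Cl2, −40 °C; then HF·pyridine, pyridine, THF, 0 °C
Reagents that add atoms: 3-chloroperbenzoic acid, O=C(OO)c1cccc(Cl)c1
Why: Rubottom oxidation: the tetrasubstituted silyl enol ether is by far the most electron-rich alkene and is epoxidized before C4=C5. The ring carbons C8 and C3 lie on one face of the enol ether with the C8 silyloxy group turned outward, so the peracid should approach the open face and give the C10–O bond cis to the C8–O bond (10R). Fluoride then opens the silyloxy epoxide to the ketol and frees O8.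

Step 16
Reactants: 24 (4E,6R,8S,10R)-13-acetoxy-8,10-dihydroxy-1-oxogermacra-4,7(11)-dien-12,6-olide; 25 angelic acid
Product: 27 (4E,6R,8S,10R)-13-acetoxy-8-angeloyloxy-10-hydroxy-1-oxogermacra-4,7(11)-dien-12,6-olide, via mixed anhydride 26 (not isolated)
Conditions: 25, 2,4,6-trichlorobenzoyl chloride, Et3N, toluene, rt; then 24, 80 °C
Reagents that add atoms: none
Why: Yamaguchi-type mixed-anhydride acylation run without a nucleophilic catalyst, the conditions under which an angeloyl group is transferred without Z-to-E isomerization. The secondary C8 hydroxyl reacts and the tertiary C10 hydroxyl does not.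

Step 17
Reactants: 27 (4E,6R,8S,10R)-13-acetoxy-8-angeloyloxy-10-hydroxy-1-oxogermacra-4,7(11)-dien-12,6-olide
Product: 28 (4E,6R,8S,10R)-10,13-diacetoxy-8-angeloyloxy-1-oxogermacra-4,7(11)-dien-12,6-olide
Conditions: Ac2O, 4-(dimethylamino)pyridine, Et3N, CH2Cl2, rt
Reagents that add atoms: acetic anhydride, CC(=O)OC(C)=O
Why: Nucleophile-catalysed acetylation of the tertiary α-ketol, the only free hydroxyl left; the mild base keeps the ketol from rearranging.

Step 18
Reactants: 28 (4E,6R,8S,10R)-10,13-diacetoxy-8-angeloyloxy-1-oxogermacra-4,7(11)-dien-12,6-olide
Product: 29 (4R,5R,6S,8S,10R)-10,13-diacetoxy-8-angeloyloxy-4,5-epoxy-1-oxogermacr-7(11)-en-12,6-olide (target)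
Conditions: mCPBA, NaHCO3, CH2Cl2, 0 °C
Reagents that add atoms: 3-chloroperbenzoic acid, O=C(OO)c1cccc(Cl)c1
Why: Prilezhaev epoxidation, stereospecific for the E-alkene; C4=C5 is the only alkene not deactivated by a carbonyl group. Allylic 1,3-strain between the C15 methyl and C6 puts H6 in the alkene plane, C7 (the ring) on one face and the lactone oxygen on the other, so the peracid should add from the exposed face that carries O6, which gives 4R,5R.

## Compound list

1 | cis,cis-cyclohexane-1,3,5-triol | O[C@@H]1C[C@H](O)C[C@H](O)C1 | starting material
2 | all-cis-5-[(tert-butyldimethylsilyl)oxy]cyclohexane-1,3-diol (meso) | O[C@@H]1C[C@H](O)C[C@H](O[Si](C)(C)C(C)(C)C)C1 | intermediate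
3 | (1R,3S,5S)-3-[(tert-butyldimethylsilyl)oxy]-5-hydroxycyclohexyl acetate | CC(=O)O[C@@H]1C[C@H](O)C[C@H](O[Si](C)(C)C(C)(C)C)C1 | intermediate
4 | (1S,3R)-3-[(tert-butyldimethylsilyl)oxy]-5-oxocyclohexyl acetate (keto acetate, not isolated) | CC(=O)O[C@@H]1CC(=O)C[C@H](O[Si](C)(C)C(C)(C)C)C1 | intermediate
5 | (R)-5-[(tert-butyldimethylsilyl)oxy]cyclohex-2-en-1-one | O=C1C=CC[C@@H](O[Si](C)(C)C(C)(C)C)C1 | intermediate
6 | (5R)-5-[(tert-butyldimethylsilyl)oxy]-1-methylcyclohex-2-en-1-ol (C1 epimers) | CC1(O)C=CC[C@@H](O[Si](C)(C)C(C)(C)C)C1 | intermediate
7 | (S)-5-[(tert-butyldimethylsilyl)oxy]-3-methylcyclohex-2-en-1-one | O=C1C[C@@H](O[Si](C)(C)C(C)(C)C)CC(C)=C1 | intermediate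
8 | (S)-5-hydroxy-3-methylcyclohex-2-en-1-one | O=C1C[C@@H](O)CC(C)=C1 | intermediate
9 | 2-methylcyclobutanone | CC1CCC1=O | starting material
10 | [(2-methylcyclobut-1-en-1-yl)oxy]di(propan-2-yl)silyl trifluoromethanesulfonate (enol silyl triflate, not isolated) | CC1=C(O[Si](C(C)C)(C(C)C)OS(=O)(=O)C(F)(F)F)CC1 | intermediate
11 | (S)-3-methyl-5-({[(2-methylcyclobut-1-en-1-yl)oxy]di(propan-2-yl)silyl}oxy)cyclohex-2-en-1-one | O=C1C[C@@H](O[Si](C(C)C)(C(C)C)OC2=C(C)CC2)CC(C)=C1 | intermediate
12 | silylene-bridged photoadduct: cis-anti-cis tricyclic ketone with O8 and O1 joined by Si(iPr)2 (not isolated) | O=C1C[C@@H]3C[C@]2(C)[C@H]1[C@@]1(C)CC[C@]12O[Si](C(C)C)(C(C)C)O3 | intermediate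
13 | cis-anti-cis 2,9-dihydroxy-1,5-dimethyltricyclo[4.4.0.0(2,5)]decan-7-one, C8 hydroxyl cis to the cyclobutane | O=C1C[C@@H](O)C[C@]2(C)[C@H]1[C@@]1(C)CC[C@]12O | intermediate
14 | cis-anti-cis 1,5-dimethyl-2,9-bis(triethylsilyloxy)tricyclo[4.4.0.0(2,5)]decan-7-one, C8 silyloxy cis to the cyclobutane (precursor of the key step) | O=C1C[C@@H](O[Si](CC)(CC)CC)C[C@]2(C)[C@H]1[C@@]1(C)CC[C@]12O[Si](CC)(CC)CC | intermediate
15 | (4E,8S)-4,10-dimethyl-1,8-bis(triethylsilyloxy)cyclodeca-1(10),4-dien-6-one, ring-cis at C1=C10 (product of the key step) | CC[Si](CC)(CC)O[C@@H]1CC(=O)/C=C(\C)CC/C(O[Si](CC)(CC)CC)=C(/C)C1 | intermediate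
16 | ethyl bromopyruvate | CCOC(=O)C(=O)CBr | starting material
17 | ethyl 3-acetoxy-2-oxopropanoate | CCOC(=O)C(=O)COC(C)=O | intermediate
18 | ethyl 3-acetoxy-2-hydroxy-2-[(8S)-4,10-dimethyl-6-oxo-1,8-bis(triethylsilyloxy)cyclodeca-1(10),4-dien-7-yl]propanoate (C7 and C11 mixture) | CC[Si](CC)(CC)O[C@@H]1C(C(O)(COC(C)=O)C(=O)OCC)C(=O)/C=C(\C)CC/C(O[Si](CC)(CC)CC)=C(/C)C1 | intermediate
19 | tertiary mesylate of 18 (not isolated) | CC[Si](CC)(CC)O[C@@H]1C(C(OS(C)(=O)=O)(COC(C)=O)C(=O)OCC)C(=O)/C=C(\C)CC/C(O[Si](CC)(CC)CC)=C(/C)C1 | intermediate
20 | ethyl 3-acetoxy-2-[(8S)-4,10-dimethyl-6-oxo-1,8-bis(triethylsilyloxy)cyclodeca-1(10),4-dien-7-ylidene]propanoate (both C7=C11 isomers) | CC[Si](CC)(CC)O[C@@H]1C(=C(COC(C)=O)C(=O)OCC)C(=O)/C=C(\C)CC/C(O[Si](CC)(CC)CC)=C(/C)C1 | intermediate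
21 | ethyl 3-acetoxy-2-[(6R,8S)-6-hydroxy-4,10-dimethyl-1,8-bis(triethylsilyloxy)cyclodeca-1(10),4-dien-7-ylidene]propanoate (both C7=C11 isomers, not isolated) | CC[Si](CC)(CC)O[C@@H]1C(=C(COC(C)=O)C(=O)OCC)[C@H](O)/C=C(\C)CC/C(O[Si](CC)(CC)CC)=C(/C)C1 | intermediate
22 | (4E,6R,8S)-13-acetoxy-1,8-bis(triethylsilyloxy)germacra-1(10),4,7(11)-trien-12,6-olide | CC[Si](CC)(CC)O[C@H]1C/C(C)=C(O[Si](CC)(CC)CC)\CC/C(C)=C/[C@H]2OC(=O)C(COC(C)=O)=C12 | intermediate
23 | (1R,10R)-1,10-epoxide of 22 (silyloxy epoxide, not isolated) | CC[Si](CC)(CC)O[C@H]1C[C@@]3(C)O[C@@]3(O[Si](CC)(CC)CC)CC/C(C)=C/[C@H]2OC(=O)C(COC(C)=O)=C12 | intermediate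
24 | (4E,6R,8S,10R)-13-acetoxy-8,10-dihydroxy-1-oxogermacra-4,7(11)-dien-12,6-olide | O[C@H]1C[C@@](C)(O)C(=O)CC/C(C)=C/[C@H]2OC(=O)C(COC(C)=O)=C12 | intermediate
25 | angelic acid, (Z)-2-methylbut-2-enoic acid | C/C=C(/C)C(=O)O | starting material
26 | angelic 2,4,6-trichlorobenzoic anhydride (not isolated) | C/C=C(/C)C(=O)OC(=O)c1c(Cl)cc(Cl)cc1Cl | intermediate
27 | (4E,6R,8S,10R)-13-acetoxy-8-angeloyloxy-10-hydroxy-1-oxogermacra-4,7(11)-dien-12,6-olide | C/C=C(/C)C(=O)O[C@H]1C[C@@](C)(O)C(=O)CC/C(C)=C/[C@H]2OC(=O)C(COC(C)=O)=C12 | intermediate
28 | (4E,6R,8S,10R)-10,13-diacetoxy-8-angeloyloxy-1-oxogermacra-4,7(11)-dien-12,6-olide | C/C=C(/C)C(=O)O[C@H]1C[C@@](C)(OC(C)=O)C(=O)CC/C(C)=C/[C@H]2OC(=O)C(COC(C)=O)=C12 | intermediate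
29 | (4R,5R,6S,8S,10R)-10,13-diacetoxy-8-angeloyloxy-4,5-epoxy-1-oxogermacr-7(11)-en-12,6-olide | C/C=C(/C)C(=O)O[C@H]1C[C@@](C)(OC(C)=O)C(=O)CC[C@@]2(C)O[C@@H]2[C@H]2OC(=O)C(COC(C)=O)=C12 | target

## Step count and least certain steps

Total step count: 18. Longest linear sequence: 17 steps (steps 1–10 and 12–18, from 1 to 29); step 11 is a one-step branch.

**Step 10 (key step).** The most likely failures are a subsequent [3,3] shift of the 1,5-diene to the divinylcyclohexanone at the temperature needed to open the tricycle, and partial opening through the other chair, which erodes the E geometry at C4=C5. Loss of the β-silyloxy group from the ketone on hot glass is a further risk. The fallback sets out from 14. The ketone is reduced with NaBH4 in MeOH at 0 °C to the tricyclic carbinol F1, in which the new hydroxyl should sit equatorial in the same chair as the C8 silyloxy group and reinforce it. F1 is opened by flash vacuum pyrolysis in the gas phase with a contact time of milliseconds, so that the cyclodecadienol F2 leaves the hot zone before it can rearrange. Oxidation of the allylic alcohol with MnO2 in CH2Cl2 returns to the route at 15.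

**Step 8 (tethered photocycloaddition).** The most likely failure is slow closure of the seven-membered silicon-containing ring onto a tetrasubstituted alkene, so that hydrogen abstraction or cleavage of the labile enol silyl link takes over. Any regioisomeric enol ether carried over from step 7 would add to this. The fallback sets out from 7 and 9 and drops the tether. Ketone 9 is converted with TESCl, NaI and Et3N in MeCN into 1-(triethylsilyloxy)-2-methylcyclobutene F3. Enone 7 is irradiated at 350 nm with an excess of F3. Both facial isomers of the cis-anti-cis adduct are expected, and the one with the silyloxy group cis to the cyclobutane, F4, is separated by chromatography. Treatment with HF·pyridine removes both silyl groups and returns to the route at 13.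

**Step 14 (reduction and lactonization).** The most likely failures are hydride delivery to the wrong face when the conformational bias of the ring opposes the catalyst, and incomplete or destructive photoisomerization of the isomer whose ester is trans to O6. The fallback sets out from 18 and changes the order of events. The C6 ketone of the aldol adduct is reduced with the same oxazaborolidine and catecholborane. The γ-hydroxy ester then closes to the saturated α-hydroxy lactone F5 whatever the configuration at C7 and C11, so no alkene geometry is involved. Dehydration of the tertiary hydroxyl toward C7 with SOCl2 and pyridine at 0 °C returns to the route at 22.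

**Step 15 (Rubottom oxidation).** The most likely failure is peracid attack on the other face of C1=C10, because the facial bias rests on a ring conformation that is argued and not secured by a rigid element. The fallback sets out from 22 and replaces substrate control by catalyst control. It is a Shi epoxidation with 1,2:4,5-di-O-isopropylidene-β-D-erythro-2,3-hexodiulo-2,6-pyranose or its enantiomer, whichever delivers oxygen to the required face. One equivalent of KHSO5 (as the triple salt 2KHSO5·KHSO4·K2SO4) is used with K2CO3 buffer in MeCN/water at 0 °C, so that only the more electron-rich enol ether reacts. HF·pyridine then returns to the route at 24; this fallback makes no compound outside the compound list (F0).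

**Step 12 (aldol).** The most likely failure is proton transfer from the acidic methylene of 17 to the lithium enolate in place of addition, followed by recovery of 15. The fallback sets out from 15 and changes the activation mode. The kinetic enolate (LiN(iPr)2, −78 °C) is trapped with TMSCl as the C6 trimethylsilyl dienol ether F6. Mukaiyama aldol addition of F6 to 17 with BF3·OEt2 in CH2Cl2 at −78 °C, in which the unhindered C7 terminus reacts in preference to the tetrasubstituted C1=C10 enol ether, returns to the route at 18.

**Step 2 (desymmetrization).** The most likely failure is acylation of the other enantiotopic hydroxyl, which would lead into the enantiomeric series. The fallback sets out from 2 and changes how the methyl group is placed. The enantiomeric monoacetate F7 is oxidized and eliminated as in step 3 to (S)-5-[(tert-butyldimethylsilyl)oxy]cyclohex-2-en-1-one F8. Conjugate addition of Me2CuLi with TMSCl in THF at −78 °C gives the trans-3-methyl trimethylsilyl enol ether F9. Saegusa oxidation with Pd(OAc)2 in MeCN restores the enone with the carbonyl where it was and returns to the route at 7.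

## Further compounds

F1 | step 10 | cis-anti-cis 1,5-dimethyl-2,9-bis(triethylsilyloxy)tricyclo[4.4.0.0(2,5)]decan-7-ol (tricyclic carbinol) | OC1C[C@@H](O[Si](CC)(CC)CC)C[C@]2(C)[C@H]1[C@@]1(C)CC[C@]12O[Si](CC)(CC)CC
F2 | step 10 | (4E,8S)-4,10-dimethyl-1,8-bis(triethylsilyloxy)cyclodeca-1(10),4-dien-6-ol (cyclodecadienol) | CC[Si](CC)(CC)O[C@@H]1CC(O)/C=C(\C)CC/C(O[Si](CC)(CC)CC)=C(/C)C1
F3 | step 8 | 1-(triethylsilyloxy)-2-methylcyclobutene | CC1=C(O[Si](CC)(CC)CC)CC1
F4 | step 8 | cis-anti-cis 9-[(tert-butyldimethylsilyl)oxy]-1,5-dimethyl-2-(triethylsilyloxy)tricyclo[4.4.0.0(2,5)]decan-7-one, C8 silyloxy cis to the cyclobutane | O=C1C[C@@H](O[Si](C)(C)C(C)(C)C)C[C@]2(C)[C@H]1[C@@]1(C)CC[C@]12O[Si](CC)(CC)CC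
F5 | step 14 | (4E,6R,8S)-13-acetoxy-11-hydroxy-1,8-bis(triethylsilyloxy)germacra-1(10),4-dien-12,6-olide (α-hydroxy lactone, C7 and C11 mixture) | CC[Si](CC)(CC)O[C@H]1C/C(C)=C(O[Si](CC)(CC)CC)\CC/C(C)=C/[C@H]2OC(=O)C(O)(COC(C)=O)C12
F0 | step 15 | none | none
F6 | step 12 | (8S)-4,10-dimethyl-1,8-bis(triethylsilyloxy)-6-(trimethylsilyloxy)cyclodeca-1(10),4,6-triene (C6 trimethylsilyl dienol ether) | CC[Si](CC)(CC)O[C@@H]1C=C(O[Si](C)(C)C)/C=C(\C)CC/C(O[Si](CC)(CC)CC)=C(/C)C1
F7 | step 2 | (1S,3R,5R)-3-[(tert-butyldimethylsilyl)oxy]-5-hydroxycyclohexyl acetate (enantiomeric monoacetate) | O[C@@H]1C[C@H](OC(C)=O)C[C@H](O[Si](C)(C)C(C)(C)C)C1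
F8 | step 2 | (S)-5-[(tert-butyldimethylsilyl)oxy]cyclohex-2-en-1-one | O=C1C=CC[C@H](O[Si](C)(C)C(C)(C)C)C1
F9 | step 2 | trans-5-[(tert-butyldimethylsilyl)oxy]-3-methyl-1-(trimethylsilyloxy)cyclohex-1-ene | C[C@H]1C[C@H](O[Si](C)(C)C(C)(C)C)CC(O[Si](C)(C)C)=C1
A1 | alternative 1 | ten-membered (E)-alkene fused to the butenolide, C1/C10 acetonide, C8 silyl ether | CC(C)(C)[Si](C)(C)O[C@H]1C[C@@]2(C)OC(C)(C)O[C@H]2CC/C(C)=C/[C@H]2OC(=O)C(COC(C)=O)=C12
A2 | alternative 2 | (8S)-8-benzyloxy-4,10-dimethylcyclodec-1(10)-en-6-one (germacrane numbering) | O=C1C[C@@H](OCc2ccccc2)C/C(C)=C/CC[C@H](C)C1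
A3 | alternative 3 | ten-membered C2 β-keto ester with the E-C4=C5 alkene | COCO[C@H]1C[C@@](C)(OC(C)=O)C(=O)C(C(=O)OCC[Si](C)(C)C)C/C(C)=C/[C@@H](O[Si](C)(C)C(C)(C)C)/C1=C(\CO[Si](C)(C)C(C)(C)C)COCc1ccc(OC)cc1
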